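The cyclohexene is closed at C1–C6. Ring atoms C1–C4 (oxygens on C1 and C4, methyl on C3) are carried as a 4-methylbutenolide reduced to its lactol, whose five-membered ring holds the C2=C3 alkene cis. The precursor is this lactol with an (E)-allylic bromide (C14) on C6=C7 and a C9 silyl ether. Indium turns the bromide into an allylindium whose C6 adds to the masked C1 aldehyde: one operation forms the C1–C6 bond and the carbocycle, sets C1 and C6, frees the C4 hydroxyl and leaves a C7 methylene. Two allylborations, an E-selective cross-metathesis and an acrylate ring-closing metathesis build the precursor.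

Key step: step 13

Remark: atoms carry the bisabolane numbers of the target (ring C1–C6, C15 the methyl on C3, C7 on C6 with its methyl C14, chain C8–C11 with oxygen on C9); the C6=C7 alkene of the cyclisation precursor is taken as E (C5 trans to C14), the geometry the chair transition state needs; allylborane 2 is defined by its SMILES as the enantiomer built from (−)-α-pinene, whatever sign a supplier prints.

Step 1
Reactants: 1 methacrolein; 2 B-allyldiisopinocampheylborane (enantiomer from (−)-α-pinene)
Product: 4 (3R)-2-methylhexa-1,5-dien-3-ol, via diisopinocampheylborinate 3 (not isolated)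
Conditions: 2 (1.1 equiv), Et2O, −78 °C; then NaOH, H2O2, 0 to 25 °C
Reagents that add atoms: none
Why: Brown allylboration through a chair Zimmerman–Traxler transition state, in which the isopinocampheyl groups of 2 steer the allyl group to the Re face of the enal carbonyl and should set C4 as R.

Step 2
Reactants: 5 3-methylbut-2-enal; 2 B-allyldiisopinocampheylborane (enantiomer from (−)-α-pinene)
Product: 7 (4R)-6-methylhepta-1,5-dien-4-ol, via diisopinocampheylborinate 6 (not isolated)
Conditions: 2 (1.1 equiv), Et2O, −78 °C; then NaOH, H2O2, 0 to 25 °C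
Reagents that add atoms: none
Why: Brown allylboration of the β,β-disubstituted enal in the same sense (Re-face attack, 1,2-addition only), which should set C9 as R.

Step 3
Reactants: 7 (4R)-6-methylhepta-1,5-dien-4-ol
Product: 8 tert-butyldimethylsilyl ether of 7
Conditions: TBSCl, imidazole, DMF, 25 °C
Reagents that add atoms: tert-butyldimethylsilyl chloride, CC(C)(C)[Si](C)(C)Cl
Why: Imidazole-promoted silylation of a secondary allylic alcohol (Corey protocol) masks the C9 oxygen for every step up to the end game.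

Step 4
Reactants: 8 silyl ether
Product: 10 (4R)-4-(tert-butyldimethylsilyloxy)-6-methylhept-5-en-1-ol, via B-alkyl-9-BBN adduct 9 (not isolated)
Conditions: 9-BBN-H, THF, 0 to 25 °C; then NaOH, H2O2, 0 °C
Reagents that add atoms: hydrogen peroxide, OO (oxygen of the new hydroxyl); 9-borabicyclo[3.3.1]nonane, B1C2CCCC1CCC2 (boron, present only in 9)
Why: Hydroboration–oxidation with 9-BBN-H is anti-Markovnikov and much faster at the monosubstituted alkene than at the trisubstituted C10=C11 alkene, so only the future C14 is oxygenated.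

Step 5
Reactants: 10 primary alcohol
Product: 11 (4R)-4-(tert-butyldimethylsilyloxy)-6-methylhept-5-enal
Conditions: TEMPO (10 mol %), PhI(OAc)2, CH2Cl2, 25 °C
Reagents that add atoms: none
Why: Oxoammonium (TEMPO) oxidation with PhI(OAc)2 as terminal oxidant stops at the aldehyde and leaves the alkene and the allylic silyl ether alone.

Step 6
Reactants: 11 aldehyde
Product: 12 (4R)-4-(tert-butyldimethylsilyloxy)-6-methyl-2-methylidenehept-5-enal
Conditions: aq. CH2O (37 %), pyrrolidine (10 mol %), EtCO2H (10 mol %), iPrOH, 45 °C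
Reagents that add atoms: formaldehyde, C=O
Why: Amine-catalysed Mannich condensation with formaldehyde and elimination (α-methylenation of an aldehyde) puts a sacrificial methylene on C7 and makes C14 the formyl group of a 2-substituted acrolein.

Step 7
Reactants: 12 2-substituted acrolein; 4 (3R)-2-methylhexa-1,5-dien-3-ol
Product: 13 (2E,5R)-2-[(2R)-2-(tert-butyldimethylsilyloxy)-4-methylpent-3-en-1-yl]-5-hydroxy-6-methylhepta-2,6-dienal
Conditions: 4 (2.5 equiv), second-generation Hoveyda–Grubbs catalyst (5 mol %), CH2Cl2, 40 °C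
Reagents that add atoms: none
Why: Olefin cross-metathesis of a terminal alkene with a 2-substituted acrolein gives the conjugated trisubstituted enal under thermodynamic control with the formyl carbon C14 trans to C5 (E), the 1,1-disubstituted and trisubstituted alkenes of both partners being too hindered to compete.

Step 8
Reactants: 13 hydroxy enal; 14 acryloyl chloride
Product: 15 acrylate of 13 at the C4 oxygen
Conditions: 14 (1.5 equiv), iPr2NEt, CH2Cl2, −20 to 0 °C
Reagents that add atoms: none
Why: O-Acylation of the only free hydroxyl with an acid chloride and a hindered amine base, placed after the cross-metathesis so that no terminal alkene is left that could close a six-membered lactone.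

Step 9
Reactants: 15 acrylate
Product: 16 (5R)-5-[(2E,5R)-5-(tert-butyldimethylsilyloxy)-3-formyl-7-methylocta-2,6-dien-1-yl]-4-methylfuran-2(5H)-one
Conditions: second-generation Grubbs catalyst (10 mol %), toluene (0.005 M), 80 °C
Reagents that add atoms: none
Why: Ring-closing metathesis of an acrylate onto a 1,1-disubstituted alkene gives the 4-methylbutenolide and ethylene, while the electron-poor trisubstituted enal alkene and the prenyl-type alkene are poor partners and closure onto C6=C7 would need ruthenium on the fully substituted C7.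

Step 10
Reactants: 16 butenolide enal
Product: 17 (5R)-5-[(2E,5R)-5-(tert-butyldimethylsilyloxy)-3-(hydroxymethyl)-7-methylocta-2,6-dien-1-yl]-4-methylfuran-2(5H)-one
Conditions: NaBH4, CeCl3·7H2O, MeOH, −78 °C
Reagents that add atoms: none
Why: Luche reduction gives clean 1,2-reduction of the enal at −78 °C, where the butenolide is not touched and the E alkene is kept.

Step 11
Reactants: 17 allylic alcohol
Product: 18 (5R)-5-[(2E,5R)-3-(bromomethyl)-5-(tert-butyldimethylsilyloxy)-7-methylocta-2,6-dien-1-yl]-4-methylfuran-2(5H)-one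
Conditions: CBr4, PPh3, CH2Cl2, −20 to 0 °C
Reagents that add atoms: carbon tetrabromide, BrC(Br)(Br)Br
Why: Appel bromination is an SN2 displacement at the primary allylic carbon, so the E geometry of C6=C7 is kept and the lactone and silyl ether are untouched.

Step 12
Reactants: 18 bromo butenolide
Product: 19 (5R)-5-[(2E,5R)-3-(bromomethyl)-5-(tert-butyldimethylsilyloxy)-7-methylocta-2,6-dien-1-yl]-4-methyl-2,5-dihydrofuran-2-ol (both anomers)
Conditions: iBu2AlH (1.2 equiv), CH2Cl2, −78 °C; aq. potassium sodium tartrate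
Reagents that add atoms: none
Why: iBu2AlH at −78 °C stops at the lactol because the tetrahedral aluminate survives until work-up, the allylic bromide and silyl ether are inert, and the crude lactol is used at once because acid or silica can dehydrate it to a furan.

Step 13
Reactants: 19 lactol bromide
Product: 21 (1R,4R,6S)-6-[(4R)-4-(tert-butyldimethylsilyloxy)-6-methylhepta-1,5-dien-2-yl]-3-methylcyclohex-2-ene-1,4-diol, via allylindium dibromide 20 (not isolated)
Conditions: In powder (2 equiv), THF/H2O 3:1 (0.01 M), 25 °C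
Reagents that add atoms: none
Why: Indium metal inserts into the allylic C14–Br bond and the allylindium adds through its γ-carbon C6 to the hydroxy-aldehyde tautomer of the lactol at C1 (SE2′, 1,2-addition), so the C1–C6 bond, the carbocycle and the C7=C14 methylene arise together and the lactol oxygen is released as the C4 hydroxyl. The closest known reaction type is the intramolecular indium or CrCl2 Barbier allylation of ω-formyl allylic bromides and of lactols in wet solvents. The ring closes in 6-exo-trig fashion on the C1 carbonyl, which C6 can reach only because the lactol origin fixes the C2=C3 alkene as cis. C1 and C6 are set together by a chair Zimmerman–Traxler transition state in which the E-allylindium places C5 and the aldehyde substituent C2 equatorial, which gives the trans C1–O/C6 relationship. The face relative to the existing C4 centre should follow from the half-chair of the forming ring, in which the C4 oxygen is pseudo-axial to avoid A(1,2) strain with the C3 methyl, which places C1–O cis to C4–O (1R,6S). The step needs γ- over α-attack, 1,2- over 1,4-addition and cyclisation over dimerisation, which the SE2′ preference of allylindium reagents, the aldehyde electrophile and the 0.01 M dilution should secure.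

Step 14
Reactants: 21 diol
Product: 22 C4 monoacetate of 21
Conditions: Novozym 435 (immobilised Candida antarctica lipase B), vinyl acetate (5 equiv), tBuOMe, 30 °C
Reagents that add atoms: vinyl acetate, CC(=O)OC=C
Why: Lipase-catalysed transesterification with an irreversible acyl donor should acetylate only the C4 hydroxyl, whose carbinol carbon lies between a methylene and a flat vinylic carbon, whereas the C1 hydroxyl is shielded by the branched substituent on C6.

Step 15
Reactants: 22 monoacetate
Product: 23 (1S,4R,6S)-4-acetoxy-6-[(2R,4R)-4-(tert-butyldimethylsilyloxy)-6-methylhept-5-en-2-yl]-3-methylcyclohex-2-en-1-ol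
Conditions: [Rh(nbd)(dppb)]BF4 (5 mol %), H2 (40 bar), CH2Cl2, 25 °C
Reagents that add atoms: none
Why: Hydroxyl-directed homogeneous hydrogenation (Brown–Evans type), in which the cationic rhodium binds the C1 hydroxyl and the neighbouring 1,1-disubstituted alkene in a chelate that keeps the C8 chain syn to C6–H to avoid A(1,2) strain and so should deliver hydrogen to the face that gives 7R, while the trisubstituted alkenes react much more slowly.

Step 16
Reactants: 23 alcohol; 24 angelic acid
Product: 26 C1 angelate of 23, via mixed anhydride 25 (not isolated)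
Conditions: 24 (2 equiv), 2,4,6-trichlorobenzoyl chloride, Et3N, toluene, 25 °C; then 23, 75 °C
Reagents that add atoms: none
Why: Yamaguchi esterification through the mixed 2,4,6-trichlorobenzoic anhydride, run without DMAP because these conditions are known to transfer the angeloyl group without Z-to-E isomerisation to the tiglate.

Step 17
Reactants: 26 silyl ether
Product: 27 C9 alcohol
Conditions: HF·pyridine, pyridine, THF, 0 to 25 °C
Reagents that add atoms: none
Why: Fluoride cleavage of the Si–O bond with pyridine-buffered HF·pyridine removes the silyl group without ester migration, hydrolysis or ionisation of the allylic C9–O bond.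

Step 18
Reactants: 27 alcohol
Product: 28 target CNP0417294.1
Conditions: Ac2O, pyridine, DMAP (5 mol %), CH2Cl2, 0 °C
Reagents that add atoms: acetic anhydride, CC(=O)OC(C)=O
Why: DMAP-catalysed acetylation of the secondary allylic alcohol at 0 °C completes the target without disturbing the angelate.

Compound list
1 | methacrolein (2-methylprop-2-enal) | CC(=C)C=O | starting material
2 | B-allyldiisopinocampheylborane, enantiomer from (−)-α-pinene | C=CCB([C@H]1C[C@H]2C[C@@H]([C@@H]1C)C2(C)C)[C@H]1C[C@H]2C[C@@H]([C@@H]1C)C2(C)C | starting material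
3 | diisopinocampheylborinate of 4 | C=C(C)[C@H](OB([C@H]1C[C@H]2C[C@@H]([C@@H]1C)C2(C)C)[C@H]1C[C@H]2C[C@@H]([C@@H]1C)C2(C)C)CC=C | intermediate
4 | (3R)-2-methylhexa-1,5-dien-3-ol | C=C(C)[C@H](O)CC=C | intermediate
5 | 3-methylbut-2-enal | CC(C)=CC=O | starting material
6 | diisopinocampheylborinate of 7 | C=CC[C@@H](OB([C@H]1C[C@H]2C[C@@H]([C@@H]1C)C2(C)C)[C@H]1C[C@H]2C[C@@H]([C@@H]1C)C2(C)C)C=C(C)C | intermediate
7 | (4R)-6-methylhepta-1,5-dien-4-ol | C=CC[C@@H](O)C=C(C)C | intermediate
8 | tert-butyldimethyl{[(4R)-6-methylhepta-1,5-dien-4-yl]oxy}silane | C=CC[C@@H](O[Si](C)(C)C(C)(C)C)C=C(C)C | intermediate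
9 | 9-[(4R)-4-(tert-butyldimethylsilyloxy)-6-methylhept-5-en-1-yl]-9-borabicyclo[3.3.1]nonane | B1(CCC[C@@H](O[Si](C)(C)C(C)(C)C)C=C(C)C)C2CCCC1CCC2 | intermediate
10 | (4R)-4-(tert-butyldimethylsilyloxy)-6-methylhept-5-en-1-ol | OCCC[C@@H](O[Si](C)(C)C(C)(C)C)C=C(C)C | intermediate
11 | (4R)-4-(tert-butyldimethylsilyloxy)-6-methylhept-5-enal | O=CCC[C@@H](O[Si](C)(C)C(C)(C)C)C=C(C)C | intermediate
12 | (4R)-4-(tert-butyldimethylsilyloxy)-6-methyl-2-methylidenehept-5-enal | C=C(C=O)C[C@@H](O[Si](C)(C)C(C)(C)C)C=C(C)C | intermediate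
13 | (2E,5R)-2-[(2R)-2-(tert-butyldimethylsilyloxy)-4-methylpent-3-en-1-yl]-5-hydroxy-6-methylhepta-2,6-dienal | C=C(C)[C@H](O)C/C=C(/C=O)C[C@@H](O[Si](C)(C)C(C)(C)C)C=C(C)C | intermediate
14 | acryloyl chloride | C=CC(=O)Cl | starting material
15 | (2E,5R)-5-(acryloyloxy)-2-[(2R)-2-(tert-butyldimethylsilyloxy)-4-methylpent-3-en-1-yl]-6-methylhepta-2,6-dienal | C=C(C)[C@H](OC(=O)C=C)C/C=C(/C=O)C[C@@H](O[Si](C)(C)C(C)(C)C)C=C(C)C | intermediate
16 | (5R)-5-[(2E,5R)-5-(tert-butyldimethylsilyloxy)-3-formyl-7-methylocta-2,6-dien-1-yl]-4-methylfuran-2(5H)-one | O=C1C=C(C)[C@H](O1)C/C=C(/C=O)C[C@@H](O[Si](C)(C)C(C)(C)C)C=C(C)C | intermediate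
17 | (5R)-5-[(2E,5R)-5-(tert-butyldimethylsilyloxy)-3-(hydroxymethyl)-7-methylocta-2,6-dien-1-yl]-4-methylfuran-2(5H)-one | O=C1C=C(C)[C@H](O1)C/C=C(/CO)C[C@@H](O[Si](C)(C)C(C)(C)C)C=C(C)C | intermediate
18 | (5R)-5-[(2E,5R)-3-(bromomethyl)-5-(tert-butyldimethylsilyloxy)-7-methylocta-2,6-dien-1-yl]-4-methylfuran-2(5H)-one | O=C1C=C(C)[C@H](O1)C/C=C(/CBr)C[C@@H](O[Si](C)(C)C(C)(C)C)C=C(C)C | intermediate
19 | (5R)-5-[(2E,5R)-3-(bromomethyl)-5-(tert-butyldimethylsilyloxy)-7-methylocta-2,6-dien-1-yl]-4-methyl-2,5-dihydrofuran-2-ol, both anomers | OC1C=C(C)[C@H](O1)C/C=C(/CBr)C[C@@H](O[Si](C)(C)C(C)(C)C)C=C(C)C | intermediate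
20 | allylindium dibromide from 19 (InBr2 on C14) | OC1C=C(C)[C@H](O1)C/C=C(/C[In](Br)Br)C[C@@H](O[Si](C)(C)C(C)(C)C)C=C(C)C | intermediate
21 | (1R,4R,6S)-6-[(4R)-4-(tert-butyldimethylsilyloxy)-6-methylhepta-1,5-dien-2-yl]-3-methylcyclohex-2-ene-1,4-diol | O[C@@H]1C=C(C)[C@H](O)C[C@H]1C(=C)C[C@@H](O[Si](C)(C)C(C)(C)C)C=C(C)C | intermediate
22 | (1R,4R,6S)-4-acetoxy-6-[(4R)-4-(tert-butyldimethylsilyloxy)-6-methylhepta-1,5-dien-2-yl]-3-methylcyclohex-2-en-1-ol | O[C@@H]1C=C(C)[C@H](OC(C)=O)C[C@H]1C(=C)C[C@@H](O[Si](C)(C)C(C)(C)C)C=C(C)C | intermediate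
23 | (1S,4R,6S)-4-acetoxy-6-[(2R,4R)-4-(tert-butyldimethylsilyloxy)-6-methylhept-5-en-2-yl]-3-methylcyclohex-2-en-1-ol | O[C@@H]1C=C(C)[C@H](OC(C)=O)C[C@H]1[C@H](C)C[C@@H](O[Si](C)(C)C(C)(C)C)C=C(C)C | intermediate
24 | angelic acid, (2Z)-2-methylbut-2-enoic acid | C/C=C(/C)C(=O)O | starting material
25 | (2Z)-2-methylbut-2-enoic 2,4,6-trichlorobenzoic anhydride | C/C=C(/C)C(=O)OC(=O)c1c(Cl)cc(Cl)cc1Cl | intermediate
26 | (1S,4R,6S)-4-acetoxy-6-[(2R,4R)-4-(tert-butyldimethylsilyloxy)-6-methylhept-5-en-2-yl]-3-methylcyclohex-2-en-1-yl (2Z)-2-methylbut-2-enoate | C/C=C(/C)C(=O)O[C@@H]1C=C(C)[C@H](OC(C)=O)C[C@H]1[C@H](C)C[C@@H](O[Si](C)(C)C(C)(C)C)C=C(C)C | intermediate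
27 | (1S,4R,6S)-4-acetoxy-6-[(2R,4R)-4-hydroxy-6-methylhept-5-en-2-yl]-3-methylcyclohex-2-en-1-yl (2Z)-2-methylbut-2-enoate | C/C=C(/C)C(=O)O[C@@H]1C=C(C)[C@H](OC(C)=O)C[C@H]1[C@H](C)C[C@@H](O)C=C(C)C | intermediate
28 | CNP0417294.1, (1S,4R,6S)-4-acetoxy-6-[(2R,4R)-4-acetoxy-6-methylhept-5-en-2-yl]-3-methylcyclohex-2-en-1-yl (2Z)-2-methylbut-2-enoate | C/C=C(/C)C(=O)O[C@@H]1C=C(C)[C@H](OC(C)=O)C[C@H]1[C@H](C)C[C@H](C=C(C)C)OC(C)=O | target

Total step count: 18. Longest linear sequence: 17 steps (steps 2 to 18).

Steps most likely to fail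

Step 13 (key step). The crude lactol may lose water to a 2,3-disubstituted furan under the Lewis-acidic indium salts, the allylindium may couple between two molecules, or the bias from C4 may be too weak to control the face of attack. The fallback closes the ring by metathesis instead of by allylation. It sets out from enal 13, which is reduced (NaBH4, CeCl3·7H2O, MeOH, −78 °C) to the diol (2E,5R)-2-[(2R)-2-(tert-butyldimethylsilyloxy)-4-methylpent-3-en-1-yl]-6-methylhepta-2,6-diene-1,5-diol F1. The primary allylic hydroxyl is brominated selectively (CBr4, PPh3, −30 °C) to the bromo alcohol F2. Indium-mediated Barbier allylation of acrolein in THF/H2O should then give the anti adduct, the triene diol F3, whose isomers at C1/C6 relative to C4 are separated by chromatography. Ring-closing metathesis of the C1 vinyl group onto the C3 isopropenyl group (second-generation Grubbs catalyst, CH2Cl2, 40 °C) forms the C2=C3 bond and comes back to the route at 21.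

Step 14. The enzyme may acylate the C1 hydroxyl as well or instead, so that the two ring hydroxyls are not told apart. The fallback replaces the enzyme by a bulky silyl chloride and merges the two acetylations. It sets out from 21, which is silylated at the less hindered C4 hydroxyl (TBSCl, imidazole, DMF, 0 °C) to the bis-silyl ether F4. Hydroxyl-directed hydrogenation as in step 15 gives the saturated alcohol F5, and Yamaguchi angeloylation as in step 16 gives the angelate F6. HF·pyridine removes both silyl groups to give the C4,C9-diol F7, and Ac2O, pyridine and DMAP acetylate both hydroxyls at once, which comes back to the route at 28.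

Step 15. The chelate may not discriminate the two faces of the C7=C14 alkene well enough, or the catalyst may also reduce the ring or prenyl alkene or isomerise the allylic alcohol. The fallback uses catalyst control on a substrate without a free hydroxyl. It sets out from 22, which is angeloylated first (conditions of step 16) to the methylene angelate F8. The 1,1-disubstituted alkene is then hydrogenated with [Ir(cod)(tBu-PHOX)]B[3,5-(CF3)2C6H3]4 (H2, 1 bar, CH2Cl2, 0 °C), the ligand being used as the antipode that gives 7R, which comes back to the route at 26.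

Further compounds
F1 | step 13 | (2E,5R)-2-[(2R)-2-(tert-butyldimethylsilyloxy)-4-methylpent-3-en-1-yl]-6-methylhepta-2,6-diene-1,5-diol | C=C(C)[C@H](O)C/C=C(/CO)C[C@@H](O[Si](C)(C)C(C)(C)C)C=C(C)C
F2 | step 13 | (3R,5E)-7-bromo-6-[(2R)-2-(tert-butyldimethylsilyloxy)-4-methylpent-3-en-1-yl]-2-methylhepta-1,5-dien-3-ol | C=C(C)[C@H](O)C/C=C(/CBr)C[C@@H](O[Si](C)(C)C(C)(C)C)C=C(C)C
F3 | step 13 | (3R,4S,6R)-4-[(4R)-4-(tert-butyldimethylsilyloxy)-6-methylhepta-1,5-dien-2-yl]-7-methylocta-1,7-diene-3,6-diol | C=C[C@@H](O)[C@@H](C[C@@H](O)C(C)=C)C(=C)C[C@@H](O[Si](C)(C)C(C)(C)C)C=C(C)C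
F4 | step 14 | (1R,4R,6S)-4-(tert-butyldimethylsilyloxy)-6-[(4R)-4-(tert-butyldimethylsilyloxy)-6-methylhepta-1,5-dien-2-yl]-3-methylcyclohex-2-en-1-ol | O[C@@H]1C=C(C)[C@H](O[Si](C)(C)C(C)(C)C)C[C@H]1C(=C)C[C@@H](O[Si](C)(C)C(C)(C)C)C=C(C)C
F5 | step 14 | (1S,4R,6S)-4-(tert-butyldimethylsilyloxy)-6-[(2R,4R)-4-(tert-butyldimethylsilyloxy)-6-methylhept-5-en-2-yl]-3-methylcyclohex-2-en-1-ol | O[C@@H]1C=C(C)[C@H](O[Si](C)(C)C(C)(C)C)C[C@H]1[C@H](C)C[C@@H](O[Si](C)(C)C(C)(C)C)C=C(C)C
F6 | step 14 | (1S,4R,6S)-4-(tert-butyldimethylsilyloxy)-6-[(2R,4R)-4-(tert-butyldimethylsilyloxy)-6-methylhept-5-en-2-yl]-3-methylcyclohex-2-en-1-yl (2Z)-2-methylbut-2-enoate | C/C=C(/C)C(=O)O[C@@H]1C=C(C)[C@H](O[Si](C)(C)C(C)(C)C)C[C@H]1[C@H](C)C[C@@H](O[Si](C)(C)C(C)(C)C)C=C(C)C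
F7 | step 14 | (1S,4R,6S)-4-hydroxy-6-[(2R,4R)-4-hydroxy-6-methylhept-5-en-2-yl]-3-methylcyclohex-2-en-1-yl (2Z)-2-methylbut-2-enoate | C/C=C(/C)C(=O)O[C@@H]1C=C(C)[C@H](O)C[C@H]1[C@H](C)C[C@@H](O)C=C(C)C
F8 | step 15 | (1R,4R,6S)-4-acetoxy-6-[(4R)-4-(tert-butyldimethylsilyloxy)-6-methylhepta-1,5-dien-2-yl]-3-methylcyclohex-2-en-1-yl (2Z)-2-methylbut-2-enoate | C/C=C(/C)C(=O)O[C@@H]1C=C(C)[C@H](OC(C)=O)C[C@H]1C(=C)C[C@@H](O[Si](C)(C)C(C)(C)C)C=C(C)C
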